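## Retrosynthetic overview

1. Endgame: 46 comes from a cis-selective Zn(Cu/Ag) reduction of a (Z)-enediyne, built by two Sonogashira couplings of cis-1,2-dichloroethene 41 with hydrindane alkyne 27 and dienoate alkyne 40.
2. Enabling feature: the ring-fusion bond C3a–C7a and the bond C5–C6 lie opposite each other in the cyclohexene, so cutting both leaves two three-carbon units (C6–C7–C7a and C3a–C4–C5) still joined through C1–C2–C3; one operation on an open chain therefore closes the cyclopentane first and the cyclohexene second.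
3. Activation: C6–C7–C7a is an allenylsilane (nucleophilic at C7a, then electrophilic at C6); C3a–C4–C5 carries a temporary C3a–C5 bond as a cyclopropane-1,1-diester (electrophilic at C3a, then nucleophilic at C5). One ester carbon becomes C15′, the other ester and the silyl group are removed.
4. Stereocontrol: C1 and C7a come from one asymmetric epoxidation relayed through the allene axis; C3a from an organocatalytic cyclopropanation (inverted in the key step); C4 and C5 by equilibration; Cα by CBS reduction.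
5. Dienoate alkyne 40: two catalytic asymmetric allylborations, cross-metathesis and a Still–Gennari olefination.

Key step: step 12

Remark (assumptions on the chemistry): locants are C1 (carbinol), C2, C3 (CMe2), C3a, C4 (bears the benzylic carbon Cα), C5 (bears the side chain), C6 (methyl), C7, C7a for the hexahydroindene, and C1′ (carboxyl) to C15′ (on C5) for the side chain. Catalyst antipodes, where specified, are those predicted by the usual transition-state models and can each be exchanged for the mirror image without changing the route.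

## Route

Step 1
Reactants: 1 3-bromo-2,2-dimethylpropan-1-ol
Product: 2 (3-bromo-2,2-dimethylpropoxy)triethylsilane
Conditions: Et3SiCl, imidazole, CH2Cl2, 0 °C to rt
Reagents that add atoms: chlorotriethylsilane, CC[Si](Cl)(CC)CC
Why: Standard silylation of a primary alcohol; the triethylsilyl ether masks the future C3a aldehyde and is the one silyl ether that Swern conditions later oxidise directly.

Step 2
Reactants: 2 bromide; 3 propyne
Product: 6 (Z)-vinyl iodide, triethyl{[(4Z)-5-iodo-2,2,4-trimethylpent-4-en-1-yl]oxy}silane, via Grignard reagent 4 (not isolated), via alkenylcopper 5 (not isolated)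
Conditions: Mg, Et2O/THF, reflux; CuBr·SMe2, Et2O/Me2S, −45 °C; propyne, −25 °C; I2, −50 to 0 °C
Reagents that add atoms: iodine, [I][I]
Why: Normant carbocupration adds the alkylcopper syn across propyne with the alkyl group on the internal carbon, and iodinolysis with retention should give the Z iodide in which the C2 chain and iodine are cis.

Step 3
Reactants: 6 vinyl iodide; 3 propyne
Product: 7 (Z)-enyne, triethyl{[(4Z)-2,2,4-trimethyloct-4-en-6-yn-1-yl]oxy}silane
Conditions: Pd(PPh3)2Cl2 (3 mol%), CuI (6 mol%), i-Pr2NH, THF, propyne (1 atm), rt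
Reagents that add atoms: none
Why: Sonogashira coupling proceeds with retention of alkene geometry.

Step 4
Reactants: 7 enyne
Product: 8 alkynyl epoxide, triethyl{2,2-dimethyl-3-[(2R,3S)-2-methyl-3-(prop-1-yn-1-yl)oxiran-2-yl]propoxy}silane
Conditions: ent-Shi ketone (L-fructose-derived, 30 mol%), Oxone (2KHSO5·KHSO4·K2SO4), K2CO3, Bu4NHSO4, MeCN/CH2(OMe)2, aq. Na2B4O7–EDTA buffer, 0 °C
Reagents that add atoms: potassium peroxymonosulfate (active part of Oxone), [K+].[O-]OS(=O)(=O)O
Why: Shi asymmetric epoxidation of a trisubstituted conjugated enyne is chemoselective for the alkene, and the spiro transition state with this ketone antipode should place oxygen on the face that sets C1 (R) and the C7a–O bond needed for the allene.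

Step 5
Reactants: 8 alkynyl epoxide
Product: 9 allenylsilane alcohol, (4R)-7-[dimethyl(phenyl)silyl]-2,2,4-trimethyl-1-(triethylsilyloxy)octa-5,6-dien-4-ol (axis Sa)
Conditions: PhMe2Si–Bpin (1.3 equiv), CuCl (10 mol%), PPh3 (10 mol%), NaOt-Bu (20 mol%), MeOH (2 equiv), THF, 0 °C
Reagents that add atoms: (dimethylphenylsilyl)boronic acid pinacol ester, C[Si](C)(B1OC(C)(C)C(C)(C)O1)c1ccccc1
Why: Copper-catalysed anti-SN2′ silylation of a propargylic epoxide (syn silylcupration, anti β-alkoxide elimination) transfers the C7a configuration into the allene axis and frees the C1 tertiary alcohol.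

Step 6
Reactants: 9 allenylsilane alcohol
Product: 10 tert-butyldimethylsilyl ether of 9
Conditions: t-BuMe2SiOTf, 2,6-lutidine, CH2Cl2, −20 to 0 °C
Reagents that add atoms: tert-butyldimethylsilyl triflate, CC(C)(C)[Si](C)(C)OS(=O)(=O)C(F)(F)F
Why: Silyl triflate silylation of a tertiary alcohol; the ether keeps C1 from ionising or binding the Lewis acid in the key step.

Step 7
Reactants: 10 bis-silyl ether
Product: 11 aldehyde, (4R)-4-(tert-butyldimethylsilyloxy)-7-[dimethyl(phenyl)silyl]-2,2,4-trimethylocta-5,6-dienal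
Conditions: (COCl)2 (4 equiv), DMSO (8 equiv), CH2Cl2, −78 to −30 °C; Et3N, −78 °C to rt
Reagents that add atoms: none
Why: Swern conditions oxidise a primary triethylsilyl ether directly to the aldehyde while the hindered tertiary silyl ether stays.

Step 8
Reactants: 11 aldehyde; 12 (triphenylphosphoranylidene)acetaldehyde
Product: 13 (E)-enal, (2E,6R)-6-(tert-butyldimethylsilyloxy)-9-[dimethyl(phenyl)silyl]-4,4,6-trimethyldeca-2,7,8-trienal
Conditions: toluene, 90 °C
Reagents that add atoms: none
Why: Wittig olefination with a stabilised ylide is E-selective, and the non-enolisable neopentyl aldehyde reacts faster than the enal product.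

Step 9
Reactants: 13 enal; 14 dimethyl 2-bromomalonate
Product: 15 formylcyclopropane diester, dimethyl (2S,3R)-2-formyl-3-(alkyl)cyclopropane-1,1-dicarboxylate (trans)
Conditions: (R)-α,α-diphenylprolinol trimethylsilyl ether (20 mol%), 2,6-lutidine (1.1 equiv), CH2Cl2, rt
Reagents that add atoms: none
Why: Iminium–enamine Michael-initiated ring closure (organocatalytic cyclopropanation of enals with bromomalonate): the (R)-catalyst should direct the malonate to the Re face of C3a, and enamine ring closure gives the trans cyclopropane.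

Step 10
Reactants: 15 formylcyclopropane; 16 (4-bromophenoxy)triisopropylsilane
Product: 18 aryl carbinol (both epimers at Cα), via arylmagnesium bromide 17 (not isolated)
Conditions: Mg, THF, rt (16 to 17); then 15, THF, −78 °C; aq. NH4Cl
Reagents that add atoms: none
Why: Grignard addition is chemoselective for the aldehyde over the hindered malonate esters at −78 °C; the carbinol centre is left uncontrolled because it is oxidised next.

Step 11
Reactants: 18 aryl carbinol
Product: 19 aroyl cyclopropane, dimethyl (2S,3R)-2-[4-(triisopropylsilyloxy)benzoyl]-3-(alkyl)cyclopropane-1,1-dicarboxylate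
Conditions: Dess–Martin periodinane, NaHCO3, CH2Cl2, rt
Reagents that add atoms: none
Why: Dess–Martin oxidation gives the aryl ketone, which shields C4 from nucleophilic opening, makes C4 epimerisable and is the handle for the Cα stereocentre.

Step 12
Reactants: 19 allenylsilane-tethered aroyl cyclopropane diester
Product: 20 trans-fused hexahydroindene with a C7 vinylsilane, a C5 geminal diester and the C4 aroyl group cis to C3
Conditions: TiCl4 (2.2 equiv), CH2Cl2 (0.01 M), −78 to −30 °C
Reagents that add atoms: none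
Why: Proposed new method: TiCl4 chelates the geminal diester and polarises the C3a–C5 bond of the triply activated cyclopropane, the allenylsilane attacks C3a through C7a in an SE2′ step (5-exo-tet closure of the cyclopentane, the malonate leaving as its titanium enolate), the β-silyl vinyl cation at C7 undergoes the 1,2-silyl shift typical of Danheiser annulations, and the malonate carbon C5 captures the cation now at C6 (six-membered closure with both former allene carbons C6 and C7 endocyclic), leaving a C7 vinylsilane. The closest known reactions are the Danheiser [3+2] annulation of 1-methyl-1-silylallenes with enones, which has the same attack, silyl shift and enolate capture, and the Lewis-acid opening of cyclopropane-1,1-diesters by allylsilanes; here the cyclopropane acts as a homologated enone, so capture gives a six- instead of a five-membered ring. C7a is set by the allene axis because the electrophile enters anti to silicon, and C3a is set by inversion at the cyclopropane carbon, so the two stereospecific events should define the trans ring fusion, while C1 is a spectator and C4 is corrected in step 14. The step needs attack at C3a and not at C4 (C4 carries the electron-poor aroyl group and would need a slower six-membered closure), loss of the malonate and not of the ketone enolate (bidentate binding of titanium to the diester), and capture at C6 and not at C7 (capture at C7 would give a strained trans-fused bicyclo[3.3.0]octane). Early loss of silicon would give the alkyne that is the entry to the fallback.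

Step 13
Reactants: 20 vinylsilane
Product: 21 diester phenol, dimethyl 1-hydroxy-4-(4-hydroxybenzoyl)-1,3,3,6-tetramethyl-1,2,3,3a,4,7a-hexahydro-5H-indene-5,5-dicarboxylate
Conditions: Bu4NF (6 equiv), DMSO/THF, 80 °C
Reagents that add atoms: none
Why: Fluoride-induced protodesilylation of an alkenyl(dimethyl)phenylsilane occurs with retention and here also removes both silyl ethers.

Step 14
Reactants: 21 diester
Product: 22 all-trans keto ester, methyl 1-hydroxy-4-(4-hydroxybenzoyl)-1,3,3,6-tetramethyl-2,3,3a,4,5,7a-hexahydro-1H-indene-5-carboxylate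
Conditions: LiCl (3 equiv), H2O (2 equiv), DMSO, 150 °C; then NaOMe (1.5 equiv), MeOH, rt, monitored
Reagents that add atoms: none
Why: Krapcho dealkoxycarbonylation followed by methoxide equilibration of the two enolisable centres C4 and C5 should lead to the all-equatorial trans,trans keto ester, the C6=C7 position being retained because conjugation would need a crowded tetrasubstituted alkene between C4 and the C6 methyl group.

Step 15
Reactants: 22 keto ester phenol
Product: 23 phenol triisopropylsilyl ether of 22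
Conditions: i-Pr3SiCl, imidazole, DMF, rt
Reagents that add atoms: chlorotriisopropylsilane, CC(C)[Si](Cl)(C(C)C)C(C)C
Why: Phenols silylate much faster than the hindered tertiary alcohol.

Step 16
Reactants: 23 aryl ketone
Product: 24 (S)-benzylic alcohol
Conditions: 2-methyl-CBS-oxazaborolidine (1 equiv, antipode chosen for the S configuration at Cα), BH3·SMe2 (2.5 equiv), toluene, −30 °C; MeOH quench
Reagents that add atoms: none
Why: Corey–Bakshi–Shibata reduction: with the aryl group as the large substituent the catalyst of suitable handedness should give the (S)-carbinol by reagent control, the ester being untouched at low temperature.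

Step 17
Reactants: 24 diol
Product: 25 bis(triethylsilyl) ether (benzylic and C1 oxygens)
Conditions: Et3SiOTf (2.5 equiv), 2,6-lutidine, CH2Cl2, −78 to 0 °C
Reagents that add atoms: triethylsilyl triflate, CC[Si](CC)(CC)OS(=O)(=O)C(F)(F)F
Why: Silyl triflate silylation protects both alcohols as fluoride-labile ethers for the hydride and coupling steps.

Step 18
Reactants: 25 ester
Product: 26 aldehyde (C15′)
Conditions: i-Bu2AlH (1.2 equiv), CH2Cl2, −78 °C; aq. KNaC4H4O6
Reagents that add atoms: none
Why: Low-temperature DIBAL-H reduction of a hindered methyl ester stops at the tetrahedral aluminate and gives the aldehyde on work-up.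

Step 19
Reactants: 26 aldehyde
Product: 27 hydrindane alkyne (C5–C15′≡C14′H)
Conditions: dimethyl (1-diazo-2-oxopropyl)phosphonate, K2CO3, MeOH, 0 °C to rt
Reagents that add atoms: Ohira–Bestmann reagent, CC(=O)C(=[N+]=[N-])P(=O)(OC)OC
Why: Ohira–Bestmann (Seyferth–Gilbert) homologation gives the terminal alkyne, and the mild base keeps the epimerisable C5 centre equatorial and trans to C4 before it is fixed.

Step 20
Reactants: 28 3-(trimethylsilyl)propynal; 29 (E)-crotylboronic acid pinacol ester
Product: 30 (3R,4R)-4-methyl-1-(trimethylsilyl)hex-5-en-1-yn-3-ol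
Conditions: (R)-TRIP phosphoric acid (5 mol%), toluene, −30 °C
Reagents that add atoms: none
Why: Chiral phosphoric acid-catalysed crotylboration through a closed chair transition state: the E-crotyl geometry gives the anti relationship and the catalyst should direct Re-face addition (C9′, C8′).

Step 21
Reactants: 30 alcohol
Product: 31 tert-butyldimethylsilyl ether of 30
Conditions: t-BuMe2SiOTf, 2,6-lutidine, CH2Cl2, −78 to 0 °C
Reagents that add atoms: tert-butyldimethylsilyl triflate, CC(C)(C)[Si](C)(C)OS(=O)(=O)C(F)(F)F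
Why: Routine silylation of a secondary propargylic alcohol.

Step 22
Reactants: 31 alkene
Product: 32 α-methyl aldehyde (C7′)
Conditions: OsO4 (2 mol%), NaIO4 (4 equiv), 2,6-lutidine, dioxane/H2O, rt
Reagents that add atoms: sodium periodate, [Na+].[O-]I(=O)(=O)=O
Why: Johnson–Lemieux cleavage of the terminal alkene leaves the hindered silyl alkyne untouched, and the lutidine buffer limits epimerisation of the α-methyl aldehyde.

Step 23
Reactants: 32 aldehyde; 33 allylboronic acid pinacol ester
Product: 34 homoallylic alcohol (C7′)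
Conditions: (R)-TRIP phosphoric acid (5 mol%), toluene, −30 °C
Reagents that add atoms: none
Why: Catalyst-controlled allylboration should add to the Re face of the α-methyl aldehyde and give the anti,anti stereotriad with the 1,3-syn diol relationship.

Step 24
Reactants: 34 alcohol
Product: 35 bis(tert-butyldimethylsilyl) ether
Conditions: t-BuMe2SiOTf, 2,6-lutidine, CH2Cl2, −78 to 0 °C
Reagents that add atoms: tert-butyldimethylsilyl triflate, CC(C)(C)[Si](C)(C)OS(=O)(=O)C(F)(F)F
Why: Routine silylation of a secondary alcohol.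

Step 25
Reactants: 35 terminal alkene; 36 methacrolein
Product: 37 (E)-2-methyl enal
Conditions: second-generation Grubbs catalyst (H2IMes)(PCy3)Cl2Ru=CHPh (5 mol%), methacrolein (5 equiv), CH2Cl2, 40 °C
Reagents that add atoms: none
Why: Cross-metathesis of a terminal alkene with methacrolein gives the E trisubstituted enal, and the silyl-capped alkyne is inert to the ruthenium carbene.

Step 26
Reactants: 37 enal; 38 methyl bis(2,2,2-trifluoroethyl)phosphonoacetate
Product: 39 (2Z,4E)-dienoate
Conditions: KN(SiMe3)2, 18-crown-6, THF, −78 °C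
Reagents that add atoms: none
Why: Still–Gennari olefination gives the Z enoate under kinetic control and leaves the E alkene unchanged.

Step 27
Reactants: 39 silyl alkyne
Product: 40 terminal alkyne (dienoate fragment)
Conditions: K2CO3 (0.3 equiv), MeOH, 0 °C, short reaction time
Reagents that add atoms: none
Why: Mild methanolysis cleaves the C(sp)–SiMe3 bond selectively while the alkyl silyl ethers and the methyl ester stay.

Step 28
Reactants: 27 hydrindane alkyne; 41 cis-1,2-dichloroethene
Product: 42 (Z)-chloroenyne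
Conditions: Pd(PPh3)4 (5 mol%), CuI (10 mol%), n-BuNH2, 41 (10 equiv), Et2O, rt
Reagents that add atoms: none
Why: Sonogashira coupling with excess cis-dichloroethene gives mono-coupling with retention of the Z geometry.

Step 29
Reactants: 42 chloroenyne; 40 dienoate alkyne
Product: 43 protected (Z)-enediyne
Conditions: Pd(PPh3)4 (5 mol%), CuI (10 mol%), piperidine, THF, rt
Reagents that add atoms: none
Why: A second Sonogashira coupling of the vinyl chloride joins the two fragments with retention.

Step 30
Reactants: 43 protected enediyne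
Product: 44 pentaol methyl ester
Conditions: Bu4NF/AcOH (1:1, 10 equiv), THF, 0 °C to rt
Reagents that add atoms: none
Why: Buffered fluoride removes the aryl, benzylic, tertiary and two secondary silyl ethers without acid, which the p-hydroxybenzylic alcohol would not tolerate.

Step 31
Reactants: 44 enediyne
Product: 45 (Z,Z,Z)-triene methyl ester
Conditions: Zn dust activated with Cu(OAc)2 and AgNO3, MeOH/H2O (1:1), rt, dark
Reagents that add atoms: none
Why: Boland reduction converts conjugated alkynes to Z alkenes without over-reduction and leaves the dienoate untouched.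

Step 32
Reactants: 45 methyl ester
Product: 46 target acid
Conditions: LiOH (5 equiv), THF/MeOH/H2O, 0 °C to rt; aq. NaH2PO4 to pH 5
Reagents that add atoms: lithium hydroxide, [Li+].[OH-]
Why: Mild saponification of the Z enoate followed by buffered acidification avoids acid-induced ionisation of the p-hydroxybenzylic alcohol.

## Compound list

1 | 3-bromo-2,2-dimethylpropan-1-ol | OCC(C)(C)CBr | starting material
2 | (3-bromo-2,2-dimethylpropoxy)triethylsilane | CC[Si](CC)(CC)OCC(C)(C)CBr | intermediate
3 | propyne | CC#C | starting material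
4 | [2,2-dimethyl-3-(triethylsilyloxy)propyl]magnesium bromide | CC[Si](CC)(CC)OCC(C)(C)C[Mg]Br | intermediate
5 | [(1Z)-2,4,4-trimethyl-5-(triethylsilyloxy)pent-1-en-1-yl]copper | CC[Si](CC)(CC)OCC(C)(C)C/C(C)=C\[Cu] | intermediate
6 | triethyl{[(4Z)-5-iodo-2,2,4-trimethylpent-4-en-1-yl]oxy}silane | CC[Si](CC)(CC)OCC(C)(C)C/C(C)=C\I | intermediate
7 | triethyl{[(4Z)-2,2,4-trimethyloct-4-en-6-yn-1-yl]oxy}silane | CC[Si](CC)(CC)OCC(C)(C)C/C(C)=C\C#CC | intermediate
8 | triethyl{2,2-dimethyl-3-[(2R,3S)-2-methyl-3-(prop-1-yn-1-yl)oxiran-2-yl]propoxy}silane | CC#C[C@@H]1O[C@]1(C)CC(C)(C)CO[Si](CC)(CC)CC | intermediate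
9 | (4R)-7-[dimethyl(phenyl)silyl]-2,2,4-trimethyl-1-(triethylsilyloxy)octa-5,6-dien-4-ol, allene axis Sa | CC(=[C@]=C[C@](C)(O)CC(C)(C)CO[Si](CC)(CC)CC)[Si](C)(C)c1ccccc1 | intermediate
10 | tert-butyldimethylsilyl ether of 9 | CC(=[C@]=C[C@](C)(O[Si](C)(C)C(C)(C)C)CC(C)(C)CO[Si](CC)(CC)CC)[Si](C)(C)c1ccccc1 | intermediate
11 | (4R)-4-(tert-butyldimethylsilyloxy)-7-[dimethyl(phenyl)silyl]-2,2,4-trimethylocta-5,6-dienal, axis Sa | CC(=[C@]=C[C@](C)(O[Si](C)(C)C(C)(C)C)CC(C)(C)C=O)[Si](C)(C)c1ccccc1 | intermediate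
12 | (triphenylphosphoranylidene)acetaldehyde | O=CC=P(c1ccccc1)(c1ccccc1)c1ccccc1 | starting material
13 | (2E,6R)-6-(tert-butyldimethylsilyloxy)-9-[dimethyl(phenyl)silyl]-4,4,6-trimethyldeca-2,7,8-trienal, axis Sa | CC(=[C@]=C[C@](C)(O[Si](C)(C)C(C)(C)C)CC(C)(C)/C=C/C=O)[Si](C)(C)c1ccccc1 | intermediate
14 | dimethyl 2-bromomalonate | COC(=O)C(Br)C(=O)OC | starting material
15 | dimethyl (2S,3R)-2-formyl-3-{(4R)-4-(tert-butyldimethylsilyloxy)-7-[dimethyl(phenyl)silyl]-2,4-dimethylocta-5,6-dien-2-yl}cyclopropane-1,1-dicarboxylate | CC(=[C@]=C[C@](C)(O[Si](C)(C)C(C)(C)C)CC(C)(C)[C@H]1[C@H](C=O)C1(C(=O)OC)C(=O)OC)[Si](C)(C)c1ccccc1 | intermediate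
16 | (4-bromophenoxy)triisopropylsilane | CC(C)[Si](Oc1ccc(Br)cc1)(C(C)C)C(C)C | starting material
17 | [4-(triisopropylsilyloxy)phenyl]magnesium bromide | CC(C)[Si](Oc1ccc([Mg]Br)cc1)(C(C)C)C(C)C | intermediate
18 | carbinol from 15 and 17 (both epimers at the carbinol carbon; other centres as in 15) | CC(=[C@]=C[C@](C)(O[Si](C)(C)C(C)(C)C)CC(C)(C)[C@H]1[C@H](C(O)c2ccc(O[Si](C(C)C)(C(C)C)C(C)C)cc2)C1(C(=O)OC)C(=O)OC)[Si](C)(C)c1ccccc1 | intermediate
19 | dimethyl (2S,3R)-2-[4-(triisopropylsilyloxy)benzoyl]-3-{(4R)-4-(tert-butyldimethylsilyloxy)-7-[dimethyl(phenyl)silyl]-2,4-dimethylocta-5,6-dien-2-yl}cyclopropane-1,1-dicarboxylate | CC(=[C@]=C[C@](C)(O[Si](C)(C)C(C)(C)C)CC(C)(C)[C@H]1[C@H](C(=O)c2ccc(O[Si](C(C)C)(C(C)C)C(C)C)cc2)C1(C(=O)OC)C(=O)OC)[Si](C)(C)c1ccccc1 | intermediate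
20 | dimethyl 1-(tert-butyldimethylsilyloxy)-7-[dimethyl(phenyl)silyl]-1,3,3,6-tetramethyl-4-[4-(triisopropylsilyloxy)benzoyl]-1,2,3,3a,4,7a-hexahydro-5H-indene-5,5-dicarboxylate; trans ring fusion, C1, C3a, C7a as in 46, aroyl group cis to C3 | CC1=C([Si](C)(C)c3ccccc3)[C@@H]2[C@@H]([C@H](C(=O)c3ccc(O[Si](C(C)C)(C(C)C)C(C)C)cc3)C1(C(=O)OC)C(=O)OC)C(C)(C)C[C@@]2(C)O[Si](C)(C)C(C)(C)C | intermediate
21 | dimethyl 1-hydroxy-4-(4-hydroxybenzoyl)-1,3,3,6-tetramethyl-1,2,3,3a,4,7a-hexahydro-5H-indene-5,5-dicarboxylate; stereocentres as in 20 | CC1=C[C@@H]2[C@@H]([C@H](C(=O)c3ccc(O)cc3)C1(C(=O)OC)C(=O)OC)C(C)(C)C[C@@]2(C)O | intermediate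
22 | methyl 1-hydroxy-4-(4-hydroxybenzoyl)-1,3,3,6-tetramethyl-2,3,3a,4,5,7a-hexahydro-1H-indene-5-carboxylate; C1, C3a, C4, C5, C7a as in 46 | CC1=C[C@@H]2[C@@H]([C@@H](C(=O)c3ccc(O)cc3)[C@@H]1C(=O)OC)C(C)(C)C[C@@]2(C)O | intermediate
23 | phenol triisopropylsilyl ether of 22 | CC1=C[C@@H]2[C@@H]([C@@H](C(=O)c3ccc(O[Si](C(C)C)(C(C)C)C(C)C)cc3)[C@@H]1C(=O)OC)C(C)(C)C[C@@]2(C)O | intermediate
24 | (S)-benzylic alcohol from 23 | CC1=C[C@@H]2[C@@H]([C@@H]([C@H](O)c3ccc(O[Si](C(C)C)(C(C)C)C(C)C)cc3)[C@@H]1C(=O)OC)C(C)(C)C[C@@]2(C)O | intermediate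
25 | bis(triethylsilyl) ether of 24 | CC1=C[C@@H]2[C@@H]([C@@H]([C@H](O[Si](CC)(CC)CC)c3ccc(O[Si](C(C)C)(C(C)C)C(C)C)cc3)[C@@H]1C(=O)OC)C(C)(C)C[C@@]2(C)O[Si](CC)(CC)CC | intermediate
26 | C5 carbaldehyde from 25 | CC1=C[C@@H]2[C@@H]([C@@H]([C@H](O[Si](CC)(CC)CC)c3ccc(O[Si](C(C)C)(C(C)C)C(C)C)cc3)[C@@H]1C=O)C(C)(C)C[C@@]2(C)O[Si](CC)(CC)CC | intermediate
27 | 5-ethynyl hydrindane (protected hydrindane alkyne) | CC1=C[C@@H]2[C@@H]([C@@H]([C@H](O[Si](CC)(CC)CC)c3ccc(O[Si](C(C)C)(C(C)C)C(C)C)cc3)[C@@H]1C#C)C(C)(C)C[C@@]2(C)O[Si](CC)(CC)CC | intermediate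
28 | 3-(trimethylsilyl)propynal | C[Si](C)(C)C#CC=O | starting material
29 | (E)-crotylboronic acid pinacol ester | C/C=C/CB1OC(C)(C)C(C)(C)O1 | starting material
30 | (3R,4R)-4-methyl-1-(trimethylsilyl)hex-5-en-1-yn-3-ol | C[Si](C)(C)C#C[C@H](O)[C@H](C)C=C | intermediate
31 | tert-butyldimethylsilyl ether of 30 | C[Si](C)(C)C#C[C@H](O[Si](C)(C)C(C)(C)C)[C@H](C)C=C | intermediate
32 | 3-(tert-butyldimethylsilyloxy)-2-methyl-5-(trimethylsilyl)pent-4-ynal (configuration as in 31) | C[Si](C)(C)C#C[C@H](O[Si](C)(C)C(C)(C)C)[C@H](C)C=O | intermediate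
33 | allylboronic acid pinacol ester | C=CCB1OC(C)(C)C(C)(C)O1 | starting material
34 | 6-(tert-butyldimethylsilyloxy)-5-methyl-8-(trimethylsilyl)oct-1-en-7-yn-4-ol (anti,anti triad as in 46) | C[Si](C)(C)C#C[C@H](O[Si](C)(C)C(C)(C)C)[C@H](C)[C@H](O)CC=C | intermediate
35 | bis(tert-butyldimethylsilyl) ether of the 4,6-diol | C[Si](C)(C)C#C[C@H](O[Si](C)(C)C(C)(C)C)[C@H](C)[C@H](O[Si](C)(C)C(C)(C)C)CC=C | intermediate
36 | methacrolein | CC(=C)C=O | starting material
37 | (2E)-5,7-bis(tert-butyldimethylsilyloxy)-2,6-dimethyl-9-(trimethylsilyl)non-2-en-8-ynal | C[Si](C)(C)C#C[C@H](O[Si](C)(C)C(C)(C)C)[C@H](C)[C@H](O[Si](C)(C)C(C)(C)C)C/C=C(C)/C=O | intermediate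
38 | methyl bis(2,2,2-trifluoroethyl)phosphonoacetate | COC(=O)CP(=O)(OCC(F)(F)F)OCC(F)(F)F | starting material
39 | methyl (2Z,4E)-7,9-bis(tert-butyldimethylsilyloxy)-4,8-dimethyl-11-(trimethylsilyl)undeca-2,4-dien-10-ynoate | C[Si](C)(C)C#C[C@H](O[Si](C)(C)C(C)(C)C)[C@H](C)[C@H](O[Si](C)(C)C(C)(C)C)C/C=C(C)/C=C\C(=O)OC | intermediate
40 | methyl (2Z,4E)-7,9-bis(tert-butyldimethylsilyloxy)-4,8-dimethylundeca-2,4-dien-10-ynoate | C#C[C@H](O[Si](C)(C)C(C)(C)C)[C@H](C)[C@H](O[Si](C)(C)C(C)(C)C)C/C=C(C)/C=C\C(=O)OC | intermediate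
41 | cis-1,2-dichloroethene | Cl/C=C\Cl | starting material
42 | (Z)-chloroenyne from 27 | CC1=C[C@@H]2[C@@H]([C@@H]([C@H](O[Si](CC)(CC)CC)c3ccc(O[Si](C(C)C)(C(C)C)C(C)C)cc3)[C@@H]1C#C/C=C\Cl)C(C)(C)C[C@@]2(C)O[Si](CC)(CC)CC | intermediate
43 | fully protected (Z)-enediyne methyl ester | CC1=C[C@@H]2[C@@H]([C@@H]([C@H](O[Si](CC)(CC)CC)c3ccc(O[Si](C(C)C)(C(C)C)C(C)C)cc3)[C@@H]1C#C/C=C\C#C[C@H](O[Si](C)(C)C(C)(C)C)[C@H](C)[C@H](O[Si](C)(C)C(C)(C)C)C/C=C(C)/C=C\C(=O)OC)C(C)(C)C[C@@]2(C)O[Si](CC)(CC)CC | intermediate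
44 | (Z)-enediyne pentaol methyl ester | CC1=C[C@@H]2[C@@H]([C@@H]([C@H](O)c3ccc(O)cc3)[C@@H]1C#C/C=C\C#C[C@H](O)[C@H](C)[C@H](O)C/C=C(C)/C=C\C(=O)OC)C(C)(C)C[C@@]2(C)O | intermediate
45 | methyl ester of the target | CC1=C[C@@H]2[C@@H]([C@@H]([C@H](O)c3ccc(O)cc3)[C@@H]1\C=C/C=C\C=C/[C@H](O)[C@H](C)[C@H](O)C/C=C(C)/C=C\C(=O)OC)C(C)(C)C[C@@]2(C)O | intermediate
46 | CNP0118468.2 | CC1=C[C@@H]2[C@@H]([C@@H]([C@H](O)c3ccc(O)cc3)[C@@H]1\C=C/C=C\C=C/[C@H](O)[C@H](C)[C@H](O)C/C=C(C)/C=C\C(=O)O)C(C)(C)C[C@@]2(C)O | target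

## Count and risks

Total step count: 32. Longest linear sequence: 24 steps (steps 1–19, then 28–32).

Step 12 (proposed new method). What may go wrong: the cascade may stop after the first ring closure with chloride-induced loss of silicon, or the malonate may fail to capture the rearranged vinyl cation. Fallback, from 19 back to 21: run the first event on purpose as a desilylative propargylation (SnCl4, CH2Cl2, −78 °C; the known SE2′ mode of allenylsilanes and the known opening of cyclopropane-1,1-diesters by allyl-type silanes) to give the cyclopentyl alkyne malonate F1. Close the cyclohexene by a Conia-ene 6-endo-dig carbocyclisation of the malonate onto the methyl-capped alkyne (Ph3PAuNTf2, 5 mol%, CH2Cl2, rt; the 5-exo mode would need a trans-fused bicyclo[3.3.0]octane) to give the C7–H hydrindene diester F2. Removal of both silyl ethers (Bu4NF, THF, 50 °C) gives 21.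

Step 9. What may go wrong: slow iminium formation and slow conjugate addition at a β-carbon next to the quaternary C3, so that conversion or facial selectivity is poor. Fallback, from 11 back to 19: Wittig olefination of 11 with the aroyl ylide F4 (toluene, 90 °C) gives the (E)-aryl enone F3. Michael-initiated ring closure of F3 with 14 under chiral phase-transfer catalysis (N-(9-anthracenylmethyl)cinchonidinium or -cinchoninium bromide, whichever delivers the (2S,3R)-cyclopropane; Cs2CO3, toluene, 0 °C), as known for chalcone-type acceptors, gives 19 directly and drops the Grignard addition and the oxidation.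

Step 4. What may go wrong: poor facial selectivity in the dioxirane epoxidation of a Z-configured trisubstituted enyne, which would erode both C1 and the allene axis. Fallback, from 6 back to 8: iodine–lithium exchange of 6 (t-BuLi, Et2O, −78 °C) and trapping with paraformaldehyde gives the (Z)-allylic alcohol F5 with retention. Sharpless asymmetric epoxidation (Ti(OiPr)4, L-(+)-diethyl tartrate, t-BuOOH, 4 Å molecular sieves, CH2Cl2, −20 °C; the nerol-type case) gives the (2S,3R)-epoxy alcohol F6. Dess–Martin oxidation gives the epoxy aldehyde F7, Ohira–Bestmann homologation gives the terminal alkynyl epoxide F8, and deprotonation (LiN(SiMe3)2, THF, −78 °C) with MeI gives 8.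

Further compounds

F1 | step 12 | dimethyl 2-{2-oxo-1-[2-(prop-1-yn-1-yl)-3-(tert-butyldimethylsilyloxy)-3,5,5-trimethylcyclopentyl]-2-[4-(triisopropylsilyloxy)phenyl]ethyl}malonate (ring centres as in 20) | CC#C[C@@H]1[C@@H]([C@H](C(=O)c2ccc(O[Si](C(C)C)(C(C)C)C(C)C)cc2)C(C(=O)OC)C(=O)OC)C(C)(C)C[C@@]1(C)O[Si](C)(C)C(C)(C)C
F2 | step 12 | dimethyl 1-(tert-butyldimethylsilyloxy)-1,3,3,6-tetramethyl-4-[4-(triisopropylsilyloxy)benzoyl]-1,2,3,3a,4,7a-hexahydro-5H-indene-5,5-dicarboxylate (stereocentres as in 20) | CC1=C[C@@H]2[C@@H]([C@H](C(=O)c3ccc(O[Si](C(C)C)(C(C)C)C(C)C)cc3)C1(C(=O)OC)C(=O)OC)C(C)(C)C[C@@]2(C)O[Si](C)(C)C(C)(C)C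
F3 | step 9 | (2E,6R)-6-(tert-butyldimethylsilyloxy)-9-[dimethyl(phenyl)silyl]-4,4,6-trimethyl-1-[4-(triisopropylsilyloxy)phenyl]deca-2,7,8-trien-1-one | CC(=[C@]=C[C@](C)(O[Si](C)(C)C(C)(C)C)CC(C)(C)/C=C/C(=O)c2ccc(O[Si](C(C)C)(C(C)C)C(C)C)cc2)[Si](C)(C)c1ccccc1
F4 | step 9 | 1-[4-(triisopropylsilyloxy)phenyl]-2-(triphenylphosphoranylidene)ethanone | CC(C)[Si](Oc1ccc(cc1)C(=O)C=P(c1ccccc1)(c1ccccc1)c1ccccc1)(C(C)C)C(C)C
F5 | step 4 | (2Z)-3,5,5-trimethyl-6-(triethylsilyloxy)hex-2-en-1-ol | CC[Si](CC)(CC)OCC(C)(C)C/C(C)=C\CO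
F6 | step 4 | {(2S,3R)-3-methyl-3-[2,2-dimethyl-3-(triethylsilyloxy)propyl]oxiran-2-yl}methanol | OC[C@@H]1O[C@]1(C)CC(C)(C)CO[Si](CC)(CC)CC
F7 | step 4 | the corresponding oxirane-2-carbaldehyde | O=C[C@@H]1O[C@]1(C)CC(C)(C)CO[Si](CC)(CC)CC
F8 | step 4 | the corresponding 3-ethynyl-2-methyloxirane | C#C[C@@H]1O[C@]1(C)CC(C)(C)CO[Si](CC)(CC)CC
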